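**Plan**

- Enabling feature: in the upper flavan unit, C4 carries both resorcinol ring A (O1 sits on C8a, ortho to C4a) and pyrogallol ring D, so O1–C8a–C4a–C4 is a latent o-quinone methide heterodiene and C2–C3 a styrene-type 2π partner.
- Retrosynthesis: remove eight benzyl ethers and one acetonide; trace upper C3–OH to C3–B; cut the upper pyran at C3–C4 and O1–C2 ([4+2]); cut the carbinol–ring D bond (aryllithium + aldehyde); take the lower cis-diol back to a flav-3-ene, then a flavanone, then (O1–C2, Cα–Cβ) an acetophenone and a bromo aldehyde.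
- Forward: lower pyran first (chalcone, oxa-Michael closure, resolution, dehydration, dihydroxylation, acetonide), then the ring D–carbinol bond, then the upper pyran by cycloaddition, then C–B oxidation and deprotection.
- Stereochemistry: lower C2 from a Ru–TsDPEN transfer-hydrogenative kinetic resolution; lower C3/C4 from OsO4 adding anti to the C2 aryl group; upper C2/C3 from the E-alkene, upper C4 from the endo transition state and the chiral phosphoric acid; upper C3–O from stereoretentive C–B oxidation.

Key step: step 11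

Assumption: the senses of induction of (S,S)-Ru–TsDPEN (step 4) and (R)-TRIP (enamide fallback, giving F3) are assigned by analogy with simpler aryl ketones and quinone methides; if either proves opposite, the mirror-image catalyst is used and nothing else changes. The enantiomer of TRIP in step 11 is chosen so that the drawn configuration is formed.

**Route**

Step 1
Reactants: 1 3,4,5-tris(benzyloxy)benzaldehyde
Product: 2 2-bromo-3,4,5-tris(benzyloxy)benzaldehyde
Conditions: NBS, MeCN, rt, dark
Reagents that add atoms: N-bromosuccinimide, O=C1CCC(=O)N1Br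
Why: Electrophilic aromatic bromination should occur at C2 (= C6), the only free ring position, activated ortho and para by two benzyloxy groups as in the trimethoxy analogue, while the polar solvent and exclusion of light keep the benzylic CH2 groups out of radical bromination.

Step 2
Reactants: 2 2-bromo-3,4,5-tris(benzyloxy)benzaldehyde; 3 1-[4-(benzyloxy)-2-hydroxyphenyl]ethan-1-one
Product: 4 (E)-1-[4-(benzyloxy)-2-hydroxyphenyl]-3-[2-bromo-3,4,5-tris(benzyloxy)phenyl]prop-2-en-1-one
Conditions: KOH, EtOH/THF, rt
Reagents that add atoms: none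
Why: Claisen–Schmidt condensation of a methyl ketone with a non-enolisable aldehyde, in which E1cB loss of water from the aldol gives the conjugated E-enone.

Step 3
Reactants: 4 the 2'-hydroxychalcone
Product: 5 racemic 7-(benzyloxy)-2-[2-bromo-3,4,5-tris(benzyloxy)phenyl]chroman-4-one
Conditions: NaOAc, EtOH, reflux
Reagents that add atoms: none
Why: Base-mediated intramolecular oxa-Michael addition of the 2'-phenoxide to the enone (chalcone–flavanone isomerisation) closes the lower pyranone and creates lower C2 as a racemate, which the next step resolves.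

Step 4
Reactants: 5 the racemic flavanone
Product: 6 (2S,4S)-7-(benzyloxy)-2-[2-bromo-3,4,5-tris(benzyloxy)phenyl]chroman-4-ol (2,4-cis)
Conditions: RuCl[(S,S)-TsDPEN](p-cymene) (cat.), HCO2H/Et3N (5:2), EtOAc, rt, stopped near half conversion
Reagents that add atoms: none
Why: Noyori–Ikariya asymmetric transfer hydrogenation used as a kinetic resolution of a racemic flavanone: the (S,S)-catalyst should deliver hydride to the carbonyl face that gives the 4S alcohol and should do so rapidly only for the (2S)-ketone, for which this is also the substrate-preferred approach to the 2,4-cis alcohol, while the (2R)-ketone is left behind and can be racemised through chalcone 4 under the conditions of step 3.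

Step 5
Reactants: 6 the cis-flavan-4-ol
Product: 8 (2S)-7-(benzyloxy)-2-[2-bromo-3,4,5-tris(benzyloxy)phenyl]-2H-chromene, via C4 sulfamate ester 7 (not isolated)
Conditions: Burgess reagent, THF, rt → 40 °C
Reagents that add atoms: none
Why: Burgess dehydration by syn elimination of the sulfamate ester of an activated benzylic alcohol can only involve the C3 hydrogens and, being non-acidic, should leave the allylic benzylic C2 stereocentre untouched.

Step 6
Reactants: 8 the flav-3-ene
Product: 9 (2R,3S,4S)-7-(benzyloxy)-2-[2-bromo-3,4,5-tris(benzyloxy)phenyl]chroman-3,4-diol (2,3-trans-3,4-cis)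
Conditions: OsO4 (cat.), NMO, acetone/H2O, 0 °C → rt
Reagents that add atoms: osmium tetroxide, O=[Os](=O)(=O)=O; N-methylmorpholine N-oxide, C[N+]1([O-])CCOCC1; water, O
Why: Upjohn syn-dihydroxylation of the styrene-type C3=C4 bond, in which osmium approaches the face opposite to the C2 aryl group and so sets C3 (S) and C4 (S) in the 2,3-trans-3,4-cis arrangement known for flav-3-enes.

Step 7
Reactants: 9 the cis-diol
Product: 10 3,4-O-isopropylidene derivative (cis-fused acetonide) of 9
Conditions: Me2C(OMe)2, PPTS (cat.), CH2Cl2, rt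
Reagents that add atoms: 2,2-dimethoxypropane, COC(C)(C)OC
Why: Acid-catalysed transketalisation of a cis-1,2-diol gives the cis-fused dioxolane, which masks both hydroxyls against the organolithium of step 9 without touching a stereocentre.

Step 8
Reactants: 11 4-(benzyloxy)-2-hydroxybenzaldehyde
Product: 12 4-(benzyloxy)-2-[(tert-butyldimethylsilyl)oxy]benzaldehyde
Conditions: TBSCl, imidazole, DMF, rt
Reagents that add atoms: tert-butyldimethylsilyl chloride, C[Si](C)(Cl)C(C)(C)C
Why: Imidazole-promoted silylation of the phenol gives a silyl ether that tolerates the aryllithium addition and is later removed by fluoride without acid.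

Step 9
Reactants: 10 the bromo acetonide; 12 the silyloxy aldehyde
Product: 15 [4-(benzyloxy)-2-hydroxyphenyl]{2,3,4-tris(benzyloxy)-6-[the acetonide-protected chroman-2-yl unit of 10]phenyl}methanol as both carbinol epimers, via aryllithium 13 (not isolated), via silyl ether carbinol 14 (not isolated)
Conditions: n-BuLi, THF, −78 °C; 12, −78 → −40 °C; AcOH then TBAF, 0 °C
Reagents that add atoms: none
Why: Bromine–lithium exchange, 1,2-addition of the aryllithium to the aldehyde and fluoride desilylation in one flask; the new carbinol centre needs no control because both epimers give the same quinone methide, and an O-to-O silyl shift in the adduct is harmless because all silyl is removed.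

Step 10
Reactants: 1 3,4,5-tris(benzyloxy)benzaldehyde; 16 bis(4,4,5,5-tetramethyl-1,3,2-dioxaborolan-2-yl)methane
Product: 18 (E)-2-[3,4,5-tris(benzyloxy)styryl]-4,4,5,5-tetramethyl-1,3,2-dioxaborolane, via lithiated diborylmethane 17 (not isolated)
Conditions: LiTMP (commercial solution), THF, 0 °C; then 1, −78 °C → rt
Reagents that add atoms: none
Why: Boron–Wittig olefination, in which the α-boryl carbanion adds to the aldehyde and syn elimination of the boron–oxygen pair gives the E-alkenyl pinacolboronate.

Step 11
Reactants: 15 the o-hydroxybenzhydrol; 18 the (E)-styryl pinacolboronate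
Product: 20 protected dimer bearing Bpin at upper C3 (upper pyran 2S/3S/4S; 2-aryl and 4-aryl cis; Bpin trans to both; lower unit as in 10), via o-quinone methide 19 (not isolated)
Conditions: TRIP (10 mol %, the enantiomer that gives upper 2S/3S/4S), 5 Å MS, toluene, 0 °C → rt, excess 18
Reagents that add atoms: none
Why: Proposed new method: the acid should dehydrate 15 to the E-o-quinone methide 19, held to the chiral phosphate as a hydrogen-bonded ion pair, whose exocyclic carbon (upper C4) attacks the boron-bearing carbon of 18 while charge builds at the benzylic carbon para to a benzyloxy group, after which the quinone methide oxygen closes O1–C2 in an asynchronous inverse-demand oxa-[4+2] cycloaddition. The closest known reaction is the chiral phosphoric acid catalysed hetero-Diels–Alder reaction of in situ generated o-quinone methides with styrenes to give 2,4-cis-diarylchromans, and a β-boryl styrene as the 2π partner is the extension. The upper pyran, the only ring formed, is closed by this [4+2] cycloaddition through the C3–C4 and O1–C2 bonds. C2/C3 trans follows from suprafacial addition to the E-alkene, C3/C4 trans (C2/C4 cis) from the aryl-endo, boron-exo approach to the E-quinone methide, and the absolute sense from the face of 19 left open by the 3,3'-aryl groups of the phosphate, with the enantiopure lower unit as a second, matched or overridden, element. The step needs C4-to-C(B) and O1-to-C(Ar) regiochemistry, secured by the aryl-stabilised benzylic cation character, and ring closure instead of alkenyl transfer with loss of boron, secured by the non-exchanging, weakly Lewis acidic pinacol ester; the mild acid and sieves should spare the acetonide and the benzylic C–O bonds, and both epimers of 15 converge on 19. If reactivity is low, the stronger N-triflylphosphoramide analogue of the catalyst (whichever enantiomer gives 20) or a larger excess of 18 are reserves that leave the disconnection unchanged.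

Step 12
Reactants: 20 the C3 boronate
Product: 21 protected dimer with upper C3–OH (upper pyran 2R/3S/4S all-trans; lower unit as in 10)
Conditions: NaBO3·4H2O, THF/H2O, rt
Reagents that add atoms: sodium perborate, [Na+].[O-]OB=O
Why: Peroxoborate oxidation of the secondary alkyl pinacolboronate proceeds by 1,2-migration of carbon from boron to oxygen with retention, so the hydroxyl appears trans to both aryl groups, and the near-neutral medium should disfavour β-elimination of the C2–O1 aryloxide.

Step 13
Reactants: 21 the acetonide alcohol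
Product: 22 octabenzyl ether of the target (upper 3-OH and lower 3,4-diol free)
Conditions: AcOH/H2O/THF (3:1:1), 40 °C
Reagents that add atoms: none
Why: Mild acid-catalysed hydrolysis of the isopropylidene acetal proceeds by cleavage at the acetal carbon and not at the benzylic lower C4–O bond, so the cis-diol configuration should be kept and the benzyl ethers are untouched.

Step 14
Reactants: 22 the octabenzyl ether
Product: 23 (2R,3S,4S)-2-(3,4,5-trihydroxyphenyl)-4-{2,3,4-trihydroxy-6-[(2R,3S,4S)-3,4,7-trihydroxychroman-2-yl]phenyl}chroman-3,7-diol (target)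
Conditions: H2 (1 atm), Pd(OH)2/C, THF/MeOH, rt
Reagents that add atoms: none
Why: Palladium-catalysed hydrogenolysis cleaves the eight aryl benzyl ethers under neutral conditions, under which secondary benzylic alcohols, the cyclic benzylic C2–O1 ethers and the doubly benzylic C4–H bond are known to persist.

**Compound list**

1 | 3,4,5-tris(benzyloxy)benzaldehyde | O=Cc1cc(OCc2ccccc2)c(OCc2ccccc2)c(OCc2ccccc2)c1 | starting material
2 | 2-bromo-3,4,5-tris(benzyloxy)benzaldehyde | O=Cc1cc(OCc2ccccc2)c(OCc2ccccc2)c(OCc2ccccc2)c1Br | intermediate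
3 | 1-[4-(benzyloxy)-2-hydroxyphenyl]ethan-1-one | CC(=O)c1ccc(OCc2ccccc2)cc1O | starting material
4 | (E)-1-[4-(benzyloxy)-2-hydroxyphenyl]-3-[2-bromo-3,4,5-tris(benzyloxy)phenyl]prop-2-en-1-one | O=C(/C=C/c1cc(OCc2ccccc2)c(OCc2ccccc2)c(OCc2ccccc2)c1Br)c1ccc(OCc2ccccc2)cc1O | intermediate
5 | racemic 7-(benzyloxy)-2-[2-bromo-3,4,5-tris(benzyloxy)phenyl]chroman-4-one | O=C1CC(c2cc(OCc3ccccc3)c(OCc3ccccc3)c(OCc3ccccc3)c2Br)Oc2cc(OCc3ccccc3)ccc12 | intermediate
6 | (2S,4S)-7-(benzyloxy)-2-[2-bromo-3,4,5-tris(benzyloxy)phenyl]chroman-4-ol | O[C@H]1C[C@@H](c2cc(OCc3ccccc3)c(OCc3ccccc3)c(OCc3ccccc3)c2Br)Oc2cc(OCc3ccccc3)ccc12 | intermediate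
7 | triethylammonium salt of the C4 O-[N-(methoxycarbonyl)sulfamate] of 6 | COC(=O)[N-]S(=O)(=O)O[C@H]1C[C@@H](c2cc(OCc3ccccc3)c(OCc3ccccc3)c(OCc3ccccc3)c2Br)Oc2cc(OCc3ccccc3)ccc12.CC[NH+](CC)CC | intermediate (not isolated)
8 | (2S)-7-(benzyloxy)-2-[2-bromo-3,4,5-tris(benzyloxy)phenyl]-2H-chromene | C1=C[C@@H](c2cc(OCc3ccccc3)c(OCc3ccccc3)c(OCc3ccccc3)c2Br)Oc2cc(OCc3ccccc3)ccc12 | intermediate
9 | (2R,3S,4S)-7-(benzyloxy)-2-[2-bromo-3,4,5-tris(benzyloxy)phenyl]chroman-3,4-diol | Brc1c(OCc2ccccc2)c(OCc2ccccc2)c(OCc2ccccc2)cc1[C@H]1Oc2cc(OCc3ccccc3)ccc2[C@H](O)[C@@H]1O | intermediate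
10 | 3,4-O-isopropylidene derivative of 9 (cis-fused dioxolane; configuration as in 9) | Brc1c(OCc2ccccc2)c(OCc2ccccc2)c(OCc2ccccc2)cc1[C@H]1Oc2cc(OCc3ccccc3)ccc2[C@H](O4)[C@@H]1OC4(C)C | intermediate
11 | 4-(benzyloxy)-2-hydroxybenzaldehyde | O=Cc1ccc(OCc2ccccc2)cc1O | starting material
12 | 4-(benzyloxy)-2-[(tert-butyldimethylsilyl)oxy]benzaldehyde | O=Cc1ccc(OCc2ccccc2)cc1O[Si](C)(C)C(C)(C)C | intermediate
13 | aryllithium from 10 (Li in place of Br) | [Li]c1c(OCc2ccccc2)c(OCc2ccccc2)c(OCc2ccccc2)cc1[C@H]1Oc2cc(OCc3ccccc3)ccc2[C@H](O4)[C@@H]1OC4(C)C | intermediate (not isolated)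
14 | O-TBS ether of 15 at the phenol (both carbinol epimers) | OC(c1ccc(OCc2ccccc2)cc1O[Si](C)(C)C(C)(C)C)c1c(OCc2ccccc2)c(OCc2ccccc2)c(OCc2ccccc2)cc1[C@H]1Oc2cc(OCc3ccccc3)ccc2[C@H](O4)[C@@H]1OC4(C)C | intermediate (not isolated)
15 | [4-(benzyloxy)-2-hydroxyphenyl]{2,3,4-tris(benzyloxy)-6-[acetonide-protected chroman-2-yl unit of 10]phenyl}methanol (both carbinol epimers) | OC(c1ccc(OCc2ccccc2)cc1O)c1c(OCc2ccccc2)c(OCc2ccccc2)c(OCc2ccccc2)cc1[C@H]1Oc2cc(OCc3ccccc3)ccc2[C@H](O4)[C@@H]1OC4(C)C | intermediate (key-step precursor)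
16 | bis(4,4,5,5-tetramethyl-1,3,2-dioxaborolan-2-yl)methane | C(B1OC(C)(C)C(C)(C)O1)B1OC(C)(C)C(C)(C)O1 | starting material
17 | lithiated bis(pinacolboryl)methane | [Li]C(B1OC(C)(C)C(C)(C)O1)B1OC(C)(C)C(C)(C)O1 | intermediate (not isolated)
18 | (E)-2-[3,4,5-tris(benzyloxy)styryl]-4,4,5,5-tetramethyl-1,3,2-dioxaborolane | CC1(C)OB(/C=C/c2cc(OCc3ccccc3)c(OCc3ccccc3)c(OCc3ccccc3)c2)OC1(C)C | intermediate
19 | E-o-quinone methide from 15 (3-benzyloxy-6-arylmethylidene-cyclohexa-2,4-dienone) | O=C1C=C(OCc2ccccc2)C=C/C1=C\c1c(OCc2ccccc2)c(OCc2ccccc2)c(OCc2ccccc2)cc1[C@H]1Oc2cc(OCc3ccccc3)ccc2[C@H](O4)[C@@H]1OC4(C)C | intermediate (not isolated)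
20 | protected dimer with Bpin at upper C3 (upper pyran 2S,3S,4S, all-trans) | C(c1ccccc1)Oc1ccc2c(c1)O[C@H](c1cc(OCc3ccccc3)c(OCc3ccccc3)c(OCc3ccccc3)c1)[C@@H](B1OC(C)(C)C(C)(C)O1)[C@@H]2c1c(OCc2ccccc2)c(OCc2ccccc2)c(OCc2ccccc2)cc1[C@H]1Oc2cc(OCc3ccccc3)ccc2[C@H](O4)[C@@H]1OC4(C)C | intermediate (key-step product)
21 | protected dimer with upper C3–OH (upper pyran 2R,3S,4S) | C(c1ccccc1)Oc1ccc2c(c1)O[C@H](c1cc(OCc3ccccc3)c(OCc3ccccc3)c(OCc3ccccc3)c1)[C@@H](O)[C@@H]2c1c(OCc2ccccc2)c(OCc2ccccc2)c(OCc2ccccc2)cc1[C@H]1Oc2cc(OCc3ccccc3)ccc2[C@H](O4)[C@@H]1OC4(C)C | intermediate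
22 | octabenzyl ether of the target | C(c1ccccc1)Oc1ccc2c(c1)O[C@H](c1cc(OCc3ccccc3)c(OCc3ccccc3)c(OCc3ccccc3)c1)[C@@H](O)[C@@H]2c1c(OCc2ccccc2)c(OCc2ccccc2)c(OCc2ccccc2)cc1[C@H]1Oc2cc(OCc3ccccc3)ccc2[C@H](O)[C@@H]1O | intermediate
23 | (2R,3S,4S)-2-(3,4,5-trihydroxyphenyl)-4-{2,3,4-trihydroxy-6-[(2R,3S,4S)-3,4,7-trihydroxychroman-2-yl]phenyl}chroman-3,7-diol | Oc1ccc2c(c1)O[C@H](c1cc(O)c(O)c(O)c1)[C@@H](O)[C@@H]2c1c([C@H]2Oc3cc(O)ccc3[C@H](O)[C@@H]2O)cc(O)c(O)c1O | target

**Count and risks**

Total steps: 14. Longest linear sequence: 12 (steps 1–7, 9, 11–14, from 1 to 23).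

Step 11 (proposed new method). The boryl alkene may be too weak a nucleophile for the hindered, di-ortho-substituted quinone methide, so that self-condensation of 19 takes over. Boron may also be lost after the first C–C bond forms (alkenyl transfer instead of ring closure), or facial control may be poor if catalyst and lower unit are mismatched. The fallback uses known chemistry and sets out from 15. The same quinone methide is generated with (R)-TRIP and trapped with the N-acetyl enamide F2 of 3,4,5-tris(benzyloxy)acetophenone, made from the purchased ketone through its oxime F1 by Fe/Ac2O reductive acetylation. The established enamide addition, N,O-acetal closure and loss of acetamide should give the 2,4-diaryl-4H-chromene F3, with upper C4 set by the catalyst. Hydroboration (BH3·SMe2) on the face opposite to the C4 aryl group, then perborate oxidation, adds H to C2 and OH to C3 in a syn sense. This gives the all-trans alcohol 21, where the route is rejoined.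

Step 4. Rate discrimination between the flavanone enantiomers may be poor, because the ortho-bromo aryl group and the electron-rich ketone slow or perturb the hydride transfer, which would leave the alcohol with low enantiopurity. The fallback sets lower C2 by enantioselective conjugate reduction instead of resolution and sets out from chalcone 4. Oxidative cyclisation (I2, DMSO, heat) gives the flavone F4. Copper hydride catalysed asymmetric 1,4-reduction (Cu(OAc)2, DTBM-SEGPHOS, silane) gives the (2S)-flavanone F5. NaBH4 then adds hydride from the less hindered face to give the 2,4-cis alcohol 6, where the route is rejoined.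

Step 9. Halogen–metal exchange may be incomplete, the aryllithium may be quenched by proton transfer from benzylic positions, or the 2,6-disubstituted aryllithium may add sluggishly to the ortho-silyloxy aldehyde. The fallback avoids the organolithium, makes the bond to ring A by electrophilic substitution and sets out from 10. Palladium-catalysed reductive carbonylation (CO/H2, TMEDA) converts the bromide into the aldehyde F6. Heating F6 with 3-(benzyloxy)phenol and phenylboronic acid (cat. propionic acid, toluene, water removal) gives, by boron-templated ortho-hydroxyalkylation para to the benzyloxy group, the benzodioxaborin F7. Exchange of boron onto pinacol releases the benzhydrol 15, where the route is rejoined.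

**Further compounds**

F1 | step 11 | 1-[3,4,5-tris(benzyloxy)phenyl]ethan-1-one oxime | CC(=NO)c1cc(OCc2ccccc2)c(OCc2ccccc2)c(OCc2ccccc2)c1
F2 | step 11 | N-{1-[3,4,5-tris(benzyloxy)phenyl]ethenyl}acetamide | C=C(NC(C)=O)c1cc(OCc2ccccc2)c(OCc2ccccc2)c(OCc2ccccc2)c1
F3 | step 11 | (4S)-7-(benzyloxy)-2-[3,4,5-tris(benzyloxy)phenyl]-4-aryl-4H-chromene (aryl = ring D with the lower unit of 10) | C(c1ccccc1)Oc1ccc2c(c1)OC(c1cc(OCc3ccccc3)c(OCc3ccccc3)c(OCc3ccccc3)c1)=C[C@@H]2c1c(OCc2ccccc2)c(OCc2ccccc2)c(OCc2ccccc2)cc1[C@H]1Oc2cc(OCc3ccccc3)ccc2[C@H](O4)[C@@H]1OC4(C)C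
F4 | step 4 | 7-(benzyloxy)-2-[2-bromo-3,4,5-tris(benzyloxy)phenyl]-4H-chromen-4-one | O=c1cc(-c2cc(OCc3ccccc3)c(OCc3ccccc3)c(OCc3ccccc3)c2Br)oc2cc(OCc3ccccc3)ccc12
F5 | step 4 | (2S)-7-(benzyloxy)-2-[2-bromo-3,4,5-tris(benzyloxy)phenyl]chroman-4-one | O=C1C[C@@H](c2cc(OCc3ccccc3)c(OCc3ccccc3)c(OCc3ccccc3)c2Br)Oc2cc(OCc3ccccc3)ccc12
F6 | step 9 | 2,3,4-tris(benzyloxy)-6-[acetonide-protected chroman-2-yl unit of 10]benzaldehyde | O=Cc1c(OCc2ccccc2)c(OCc2ccccc2)c(OCc2ccccc2)cc1[C@H]1Oc2cc(OCc3ccccc3)ccc2[C@H](O4)[C@@H]1OC4(C)C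
F7 | step 9 | 7-(benzyloxy)-2-phenyl-4-aryl-4H-1,3,2-benzodioxaborin (aryl as in F6, both C4 epimers) | c1ccccc1B1OC(c2c(OCc3ccccc3)c(OCc3ccccc3)c(OCc3ccccc3)cc2[C@H]2Oc3cc(OCc5ccccc5)ccc3[C@H](O4)[C@@H]2OC4(C)C)c2ccc(OCc3ccccc3)cc2O1
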